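Assumption: the structure carries no descriptor for the C6–C8' biaryl axis, so the racemate is the goal and no step is asked to control the axis.

Coumarin numbering is used throughout: unprimed atoms belong to the unit joined through C6, primed atoms to the unit joined through C8'.

## Analysis of the target

Target 17 is 4,4',7,7'-tetramethoxy-5,5'-dimethyl-6,8'-bicoumarin: two identical 4,7-dimethoxy-5-methyl-2H-chromen-2-one bicycles, bonded from C6 of one to C8' of the other. It has no stereocentre. Its only stereogenic element is the C6–C8' axis, held by four ortho neighbours (the C5 methyl group, the C7 and C7' methoxy groups and the ring oxygen on C8a'). The sensitive groups are the two lactones, which open with hydroxide or alkoxide, and the two 4-methoxy enol ethers, which are vinylogous carbonates and are cleaved by acid or Lewis acid; both are best made last. The main difficulty is the junction: a 6,8' link cannot come from dimerising one monomer, and a cross-coupling would have to join two electron-rich carbons that each carry two ortho substituents. Both benzene rings are also crowded (one hydrogen each, at C8 and at C6'), so every substituent needs positional control. The strategy rests on the unprimed ring: the chain C8(H)–C7(O)–C6(aryl)–C5(CH3)–C4a is a 1,4-enyne in disguise, with C6 as a former ketone carbon, and C8a with its oxygen is one molecule of CO. It also uses the primed ring, which as a 2,6-dimethoxy-4-methylphenyl group on C6 is symmetric, so C4a' and C6' are the same position until the first substituent enters.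

## Retrosynthetic reasoning

**17 to 16.** The two O–CH3 bonds at C4 and C4' are cut first. These enol ethers are the most labile groups, so they are formed last. The forward reaction must alkylate the C4 oxygen of each 4-hydroxycoumarin unit of 16 and not C3.

**16 to 15.** In each pyranone C2–C3 and C2–O1 are cut, which removes C2 and C2' as one-carbon units at the carbonic acid level. What remains is an ortho-hydroxyacetophenone on each ring, compound 15. The cut is made here because both heterocycles are identical and can be closed in one double operation. The forward reaction must acylate each methyl ketone enolate on carbon with a dialkyl carbonate and let the neighbouring phenoxide close the lactone.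

**15 to 14.** The hydroxyl groups at C8a and C8a' are traced back to methyl ethers. The forward reaction must cleave only the methoxy group ortho to each acetyl carbonyl and leave the C7 and C7' ethers; chelation to a boron Lewis acid does this.

**14 to 13.** The aryl–acetyl bonds C4a–C4 and C4a'–C4' are cut. In the unprimed ring of 13, C4a is ortho and para to the two methoxy groups and more open than C8, which lies between them. In the primed ring the two free positions are equivalent, and one acetyl group deactivates each ring against a second. Both rings can therefore be acetylated in one Friedel–Crafts operation.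

**13 to 11 (through 12).** The ethers at C7 and C8a are traced to the acetate and the free phenol of 11. The difference between these two oxygens is not kept, because the ortho-selective cleavage in the step to 15 re-creates it, and in return both rings go through the endgame together.

**11 to 8 and 9 (key disconnection).** C8–C8a and C4a–C8a are cut and the acetoxy group is moved back from C7 to C6. This dismantles the unprimed benzene ring so that the biaryl bond becomes a bond from an aromatic carbon to an sp3 carbinol carbon. The hindered arene–arene coupling is thereby avoided, which a direct cut of C6–C8' would not achieve. The forward reaction must shift the ester 1,2, take up one CO 9 between the alkyne terminus and the alkene terminus of 8, and aromatise.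

**8 to 5 and 6.** The C6–C7 bond and the O–acyl bond are cut. The forward reaction is 1,2-addition of the acetylide 6 to the hindered ketone 5 and acylation of alkoxide 7 in the same flask.

**5 to 4 to 1 and 2.** After an oxidation-level change, C6–C8' is cut. The forward reaction is lithiation of 1 between its methoxy groups to aryllithium 3 and addition to the aldehyde of 2. Compound 2 supplies C6, C5, the C5 methyl group and C4a.

## Alternatives that were turned down

**Alternative 1:** Disconnection: both pyranones are removed at once by cutting C4a–C4, C3–C2 and C2–O1 and their primed counterparts. This leaves the bis(ortho-iodophenol) biaryl A2 (iodine on C4a and C4a', hydroxyl on C8a and C8a'), two molecules of the silyl-capped ynol ether A3 and two molecules of CO 9.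
- Forward key step: a palladium-catalysed carbonylative annulation run twice in one flask. Zerovalent palladium enters each C–I bond, A3 inserts with the aryl group on the methoxy-bearing carbon, 9 inserts and the phenol closes the lactone. The product is the 3,3'-bis(trimethylsilyl)bicoumarin A1, which needs desilylation to reach 17.
- For it: the 4-methoxy groups arrive with the alkyne, so carbonate closure and O-methylation are not needed. The steric and electronic bias of A3 both point to the right orientation.
- Against it: A2 already contains the complete tetra-ortho-substituted biaryl, so the hardest bond is not addressed. Each C–I bond is flanked by a methyl and a hydroxyl group, which slows oxidative addition and insertion. Five components must combine in the right order twice. A3 is a fragile ynol ether under hot basic conditions.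
- Comparison: its endgame is shorter than the chosen one. The chosen strategy offers a construction of the biaryl itself and robust pyranone chemistry.

**Alternative 2:** Disconnection: the unprimed benzene ring is cut at C5–C6 and C7–C8. The pyranone ester A5 supplies C8, C8a, C4a and C5, and the aryl ynol ether A6 supplies C6 and C7.
- Forward key step: thermal Diels–Alder addition of A6 across the diene of A5, then loss of carbon dioxide A7 from the bridged lactone, giving benzoate A4.
- For it: one step gives a fully substituted ring with every substituent placed, including a carbon substituent at C4a. No Friedel–Crafts regiochemistry arises in that ring, and here it is stronger than the chosen route. The polarity of the partners matches the required orientation.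
- Against it: C5–C6 must form between a methyl-bearing diene terminus and an alkyne carbon carrying a 2,6-dimethoxyaryl group. The 4-methoxy group makes A5 a poor electron-deficient diene, so temperatures are needed that A6 is unlikely to survive. A6 needs a multistep preparation. After A4 the ester must be homologated and C8a unmasked, while the primed ring needs its own acetylation sequence.
- Comparison: the chosen strategy offers a catalytic ring formation on a three-step precursor and an intermediate, 13, whose two rings are elaborated in parallel.

**Alternative 3:** Disconnection: the primed benzene ring is cut at C4a'–C5' and C7'–C8'. This gives the β-keto ester A9, which carries the future unprimed ring as an aryl group, and methyl but-2-ynoate A10.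
- Forward key step: the sodium enolate of A9 adds through its central carbon (C4a') to the methyl-bearing alkyne carbon of A10 (C5'). The benzylic carbon (C8') then condenses onto the ester carbon of A10 (C7'), and aromatisation gives the aryl orsellinate A8.
- For it: cheap, metal-free, no CO pressure. The carbon substituent at C4a' is placed unambiguously. The two phenols of A8 are differentiated by hydrogen bonding to the ester, so C7'–OH could be methylated selectively. On cost and on regiochemical definition of the primed ring it is stronger than the chosen route.
- Against it: the Michael adduct can lactonise through oxygen to a 2-pyranone instead of closing through carbon. The closing bond forms at a carbon bearing a di-ortho-substituted aryl group. A9 needs several steps. After A8 the two rings need different sequences to their pyranones, which lengthens the endgame.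
- Comparison: the chosen strategy offers a short, symmetric endgame and the biaryl bond through a simple carbonyl addition.

Key step: step 4

## Route

Step 1
Reactants: 1 3,5-dimethoxytoluene; 2 methacrolein
Product: 4 racemic 1-(2,6-dimethoxy-4-methylphenyl)-2-methylprop-2-en-1-ol, via (2,6-dimethoxy-4-methylphenyl)lithium 3 (not isolated)
Conditions: n-BuLi, THF, 0 °C to rt; then 2, −78 °C; H2O
Reagents that add atoms: none
Why: Directed ortho-lithiation removes the ring hydrogen between the two methoxy groups of 1, which is the most acidic and is held by both oxygens. The hard aryllithium 3 then adds 1,2 to the aldehyde of 2 at low temperature; the carbinol centre is racemic and is removed in step 2.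

Step 2
Reactants: 4 racemic 1-(2,6-dimethoxy-4-methylphenyl)-2-methylprop-2-en-1-ol
Product: 5 1-(2,6-dimethoxy-4-methylphenyl)-2-methylprop-2-en-1-one
Conditions: Dess–Martin periodinane, pyridine, CH2Cl2, 0 °C to rt
Reagents that add atoms: none
Why: Dess–Martin oxidation of a secondary benzylic and allylic alcohol; the reagent does not rely on benzylic conjugation, which the two ortho methoxy groups twist away, and pyridine buffers the acetic acid so that the carbinol does not ionise.

Step 3
Reactants: 5 1-(2,6-dimethoxy-4-methylphenyl)-2-methylprop-2-en-1-one; 6 ethynylmagnesium bromide
Product: 8 racemic 3-(2,6-dimethoxy-4-methylphenyl)-4-methylpent-4-en-1-yn-3-yl acetate, via bromomagnesium tertiary alkoxide 7 (not isolated)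
Conditions: 6, THF, −78 to 0 °C; then Ac2O, DMAP (cat.), 0 °C to rt; cold aq NaHCO3; Et3N-deactivated SiO2
Reagents that add atoms: acetic anhydride, CC(=O)OC(C)=O
Why: 1,2-Addition of an alkynyl Grignard reagent to a ketone without α-hydrogens; the linear sp nucleophile is small, alkynyl groups transfer poorly in the conjugate sense, and the ortho methoxy groups can hold magnesium near the carbonyl group. Alkoxide 7 is acetylated in the same flask under DMAP catalysis, so the ionisable free carbinol is never handled; the new quaternary centre is racemic and becomes sp2 in step 4.

Step 4
Reactants: 8 racemic 3-(2,6-dimethoxy-4-methylphenyl)-4-methylpent-4-en-1-yn-3-yl acetate; 9 carbon monoxide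
Product: 11 4-hydroxy-2',6'-dimethoxy-4',6-dimethyl-[1,1'-biphenyl]-2-yl acetate, via cyclohexadienone tautomer 10 (not isolated)
Conditions: [RhCl(CO)2]2 (5 mol %), CO (30 atm), 1,2-dichloroethane, 80 °C
Reagents that add atoms: none
Why: The reaction type is the known rhodium-catalysed (5+1) carbonylative benzannulation of 3-acyloxy-1,4-enynes to resorcinol monoesters, used here on a tertiary ester with an aryl group on the carbinol carbon. Monovalent rhodium binds the terminal alkyne of 8, the acetate carbonyl oxygen attacks the internal alkyne carbon (C7) to give a five-membered dioxolenium ion, and cleavage of the old C6–O bond completes the 1,2-acyloxy shift and leaves a rhodium carbene at C8 conjugated with C7=C6 and C5=C4a. This metalla-triene closes in a six-electron process to a rhodacyclohexadiene, CO 9 inserts and reductive elimination forms C8–C8a and C4a–C8a (capture of the carbene by CO to a dienylketene and 6π electrocyclisation is the equivalent route), so the benzene ring is closed as a six-membered carbocycle from five chain carbons and one CO, and dienone 10 enolises to phenol 11. No stereocentre is formed: the carbinol centre of 8 becomes the sp2 carbon C6, and the biaryl axis of 11 is not stereogenic because the primed ring is still symmetric. The step needs the 1,2- and not the 1,3-acyloxy shift, which the terminal alkyne secures, since the 1,3-shift to an allenyl ester is the path of internal alkynes. It needs CO capture to outrun the Rautenstrauch-type closure to a cyclopentenone, which is why the CO pressure is high, and it needs the tertiary ester not to ionise, which the neutral medium free of Lewis acid serves. Closure requires the isopropenyl group cis to the carbene carbon across C7=C6, the geometry that keeps the bulky aryl group away from rhodium, and the other isomer cannot cyclise onto the aryl ring because both ortho positions carry methoxy groups, so it can only return through the reversible acyloxy shift.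

Step 5
Reactants: 11 4-hydroxy-2',6'-dimethoxy-4',6-dimethyl-[1,1'-biphenyl]-2-yl acetate
Product: 13 2,2',4,6'-tetramethoxy-4',6-dimethyl-1,1'-biphenyl, via biaryl resorcinol 12 (not isolated)
Conditions: K2CO3, MeOH, rt, argon; evaporate; then MeI, K2CO3, DMF, rt
Reagents that add atoms: iodomethane, CI
Why: Base-catalysed transesterification moves the aryl acetate onto the solvent and gives resorcinol 12, which is air-sensitive as its dianion and is methylated directly. Williamson ether synthesis on both phenoxides with a soft, unhindered electrophile in a dipolar aprotic solvent favours O- over C-alkylation.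

Step 6
Reactants: 13 2,2',4,6'-tetramethoxy-4',6-dimethyl-1,1'-biphenyl
Product: 14 3',5-diacetyl-2,2',4,6'-tetramethoxy-4',6-dimethyl-1,1'-biphenyl (racemic about the axis)
Conditions: AcCl, TiCl4, CH2Cl2, 0 °C to rt
Reagents that add atoms: acetyl chloride, CC(=O)Cl
Why: Friedel–Crafts acylation, once on each ring. In the unprimed ring C4a is ortho to the C8a methoxy group, para to the C7 methoxy group and next to the methyl group, while C8 is squeezed between two methoxy groups, so the bulky acylium complex takes C4a. In the primed ring the two free positions are equivalent, so the first acetyl group defines C4a', and each ring is deactivated against a second acylation.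

Step 7
Reactants: 14 3',5-diacetyl-2,2',4,6'-tetramethoxy-4',6-dimethyl-1,1'-biphenyl
Product: 15 3',5-diacetyl-2,6'-dimethoxy-4',6-dimethyl-[1,1'-biphenyl]-2',4-diol
Conditions: BCl3, CH2Cl2, −78 to 0 °C; H2O
Reagents that add atoms: none
Why: Chelation-controlled ether cleavage: BCl3 binds each acetyl oxygen and reaches only the ortho methoxy group (C8a, C8a'), whose methyl group is removed by chloride within a six-membered boron chelate. The C7 and C7' methoxy groups are para to the acetyl groups, cannot chelate and stay.

Step 8
Reactants: 15 3',5-diacetyl-2,6'-dimethoxy-4',6-dimethyl-[1,1'-biphenyl]-2',4-diol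
Product: 16 4,4'-dihydroxy-7,7'-dimethoxy-5,5'-dimethyl-2H,2'H-[6,8'-bichromene]-2,2'-dione
Conditions: NaH, (MeO)2CO, toluene, reflux; then 1 M HCl
Reagents that add atoms: dimethyl carbonate, COC(=O)OC
Why: Carbonate condensation to 4-hydroxycoumarins: excess NaH forms the phenoxide and the methyl ketone enolate, which is C-acylated by dimethyl carbonate (Claisen condensation), and the phenoxide closes the lactone on the β-keto ester. The acidic product stays as its enolate until work-up, which drives both closures.

Step 9
Reactants: 16 4,4'-dihydroxy-7,7'-dimethoxy-5,5'-dimethyl-2H,2'H-[6,8'-bichromene]-2,2'-dione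
Product: 17 4,4',7,7'-tetramethoxy-5,5'-dimethyl-2H,2'H-[6,8'-bichromene]-2,2'-dione (target, racemic about the C6–C8' axis)
Conditions: Me2SO4, K2CO3, acetone, reflux
Reagents that add atoms: dimethyl sulfate, COS(=O)(=O)OC
Why: O-Alkylation of a vinylogous acid: the 4-hydroxycoumarin anions react with the hard electrophile at the C4 oxygen, and the weak base leaves the lactones closed.

## Compound list

1 | 3,5-dimethoxytoluene | COc1cc(C)cc(OC)c1 | starting material
2 | methacrolein (2-methylprop-2-enal) | C=C(C)C=O | starting material
3 | (2,6-dimethoxy-4-methylphenyl)lithium, formed in the flask and not isolated | [Li]c1c(OC)cc(C)cc1OC | intermediate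
4 | racemic 1-(2,6-dimethoxy-4-methylphenyl)-2-methylprop-2-en-1-ol | C=C(C)C(O)c1c(OC)cc(C)cc1OC | intermediate
5 | 1-(2,6-dimethoxy-4-methylphenyl)-2-methylprop-2-en-1-one | C=C(C)C(=O)c1c(OC)cc(C)cc1OC | intermediate
6 | ethynylmagnesium bromide | C#C[Mg]Br | starting material
7 | bromomagnesium 3-(2,6-dimethoxy-4-methylphenyl)-4-methylpent-4-en-1-yn-3-olate (racemic), formed in the flask and not isolated | C=C(C)C(C#C)(O[Mg]Br)c1c(OC)cc(C)cc1OC | intermediate
8 | racemic 3-(2,6-dimethoxy-4-methylphenyl)-4-methylpent-4-en-1-yn-3-yl acetate | C=C(C)C(C#C)(OC(C)=O)c1c(OC)cc(C)cc1OC | intermediate
9 | carbon monoxide | [C-]#[O+] | starting material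
10 | 6-(2,6-dimethoxy-4-methylphenyl)-5-methyl-3-oxocyclohexa-1,5-dien-1-yl acetate, formed in the flask and not isolated | CC(=O)OC1=CC(=O)CC(C)=C1c1c(OC)cc(C)cc1OC | intermediate
11 | 4-hydroxy-2',6'-dimethoxy-4',6-dimethyl-[1,1'-biphenyl]-2-yl acetate | CC(=O)Oc1cc(O)cc(C)c1-c1c(OC)cc(C)cc1OC | intermediate
12 | 2',6'-dimethoxy-4',6-dimethyl-[1,1'-biphenyl]-2,4-diol, formed in the flask and not isolated | Cc1cc(O)cc(O)c1-c1c(OC)cc(C)cc1OC | intermediate
13 | 2,2',4,6'-tetramethoxy-4',6-dimethyl-1,1'-biphenyl | COc1cc(OC)cc(C)c1-c1c(OC)cc(C)cc1OC | intermediate
14 | 3',5-diacetyl-2,2',4,6'-tetramethoxy-4',6-dimethyl-1,1'-biphenyl (racemic about the axis) | CC(=O)c1c(OC)cc(OC)c(c1C)-c1c(OC)cc(C)c(C(C)=O)c1OC | intermediate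
15 | 3',5-diacetyl-2,6'-dimethoxy-4',6-dimethyl-[1,1'-biphenyl]-2',4-diol (racemic about the axis) | CC(=O)c1c(O)cc(OC)c(c1C)-c1c(OC)cc(C)c(C(C)=O)c1O | intermediate
16 | 4,4'-dihydroxy-7,7'-dimethoxy-5,5'-dimethyl-2H,2'H-[6,8'-bichromene]-2,2'-dione (racemic about the axis) | COc1cc2oc(=O)cc(O)c2c(C)c1-c1c(OC)cc(C)c2c(O)cc(=O)oc12 | intermediate
17 | 4,4',7,7'-tetramethoxy-5,5'-dimethyl-2H,2'H-[6,8'-bichromene]-2,2'-dione (racemic about the axis) | COc1cc2oc(=O)cc(OC)c2c(C)c1-c1c(OC)cc(C)c2c(OC)cc(=O)oc12 | target

## Step count and risks

Total: 9 steps. Longest linear sequence: 9 steps, from 1 to 17; compounds 2, 6 and 9 enter along this line.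

**Step 4 (key step).** The most likely failure is ionisation of the ester, which is tertiary, benzylic to an electron-rich arene, allylic and propargylic, leading to elimination or ester transposition before the 1,2-shift. The second risk is closure of the vinyl carbene without CO uptake, if capture is slowed by crowding between the acetoxy group and the aryl-bearing carbon. The fallback gives up the benzannulation and makes the biaryl bond by cross-coupling; it sets out from 1 and from aryllithium 3 and returns at 13. Aryllithium 3 is quenched with trimethyl borate and hydrolysed to (2,6-dimethoxy-4-methylphenyl)boronic acid F1. Compound 1 is brominated with N-bromosuccinimide in acetonitrile, ortho to the methyl group and para to a methoxy group, to 2-bromo-1,5-dimethoxy-3-methylbenzene F2. Suzuki–Miyaura coupling of F1 and F2 with Pd(OAc)2, SPhos and K3PO4 in toluene at 100 °C gives 13. This accepts a tetra-ortho-substituted coupling and a boronic acid prone to protodeboronation, which the main route avoids.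

**Step 3.** Addition to the ketone carbon, shielded by two ortho methoxy groups and cross-conjugated, may be slow enough for conjugate addition or enone polymerisation to compete, and the hindered alkoxide may be captured incompletely. The fallback reverses the order of the two carbonyl additions; it sets out from 2 and aryllithium 3 and returns at 8. LiC≡CSiMe3 adds to 2 to give 2-methyl-5-(trimethylsilyl)pent-1-en-4-yn-3-ol F3. Dess–Martin oxidation gives 2-methyl-5-(trimethylsilyl)pent-1-en-4-yn-3-one F4, an unhindered ketone. Aryllithium 3 adds to F4 at −78 °C and acetic anhydride is added to the same flask, giving 3-(2,6-dimethoxy-4-methylphenyl)-4-methyl-1-(trimethylsilyl)pent-4-en-1-yn-3-yl acetate F5. The silyl group is removed with Bu4NF buffered by acetic acid in THF at 0 °C to give 8.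

**Step 6.** Acylation at C8 may compete with C4a, and the strong Lewis acid may cleave methoxy groups early. The fallback uses a weaker, bulkier electrophile and builds the acetyl groups in stages; it sets out from 13 and returns at 14. Vilsmeier–Haack formylation (POCl3, DMF) gives 2,2',4,6'-tetramethoxy-4',6-dimethyl-[1,1'-biphenyl]-3',5-dicarbaldehyde F6. MeMgBr gives the bis(1-hydroxyethyl) compound 1,1'-(2,2',4,6'-tetramethoxy-4',6-dimethyl-[1,1'-biphenyl]-3',5-diyl)di(ethan-1-ol) F7, and Dess–Martin oxidation gives 14.

**Step 8.** The double condensation may stall: each acetyl group lies between a methyl group and a phenoxide, so intermolecular C-acylation of the enolate is slow, and closure of only one ring or O-carbonate formation may result. The fallback makes the acyl transfer intramolecular; it sets out from 15 and returns at 16. Methyl chloroformate and pyridine give the bis(methyl carbonate) 3',5-diacetyl-2,6'-dimethoxy-4',6-dimethyl-[1,1'-biphenyl]-2',4-diyl dimethyl bis(carbonate) F8. LiN(SiMe3)2 in THF then transfers each carbonate carbonyl from oxygen to the enolate carbon in the Baker–Venkataraman manner, and lactonisation and acidic work-up give 16.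

## Further compounds

F1 | step 4 | (2,6-dimethoxy-4-methylphenyl)boronic acid | OB(O)c1c(OC)cc(C)cc1OC
F2 | step 4 | 2-bromo-1,5-dimethoxy-3-methylbenzene | COc1cc(OC)c(Br)c(C)c1
F3 | step 3 | racemic 2-methyl-5-(trimethylsilyl)pent-1-en-4-yn-3-ol | C=C(C)C(O)C#C[Si](C)(C)C
F4 | step 3 | 2-methyl-5-(trimethylsilyl)pent-1-en-4-yn-3-one | C=C(C)C(=O)C#C[Si](C)(C)C
F5 | step 3 | racemic 3-(2,6-dimethoxy-4-methylphenyl)-4-methyl-1-(trimethylsilyl)pent-4-en-1-yn-3-yl acetate | C=C(C)C(C#C[Si](C)(C)C)(OC(C)=O)c1c(OC)cc(C)cc1OC
F6 | step 6 | 2,2',4,6'-tetramethoxy-4',6-dimethyl-[1,1'-biphenyl]-3',5-dicarbaldehyde | O=Cc1c(OC)cc(OC)c(c1C)-c1c(OC)cc(C)c(C=O)c1OC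
F7 | step 6 | 1,1'-(2,2',4,6'-tetramethoxy-4',6-dimethyl-[1,1'-biphenyl]-3',5-diyl)di(ethan-1-ol), mixture of stereoisomers | CC(O)c1c(OC)cc(OC)c(c1C)-c1c(OC)cc(C)c(C(C)O)c1OC
F8 | step 8 | 3',5-diacetyl-2,6'-dimethoxy-4',6-dimethyl-[1,1'-biphenyl]-2',4-diyl dimethyl bis(carbonate) | CC(=O)c1c(OC(=O)OC)cc(OC)c(c1C)-c1c(OC)cc(C)c(C(C)=O)c1OC(=O)OC
A1 | alternative 1 | 4,4',7,7'-tetramethoxy-5,5'-dimethyl-3,3'-bis(trimethylsilyl)-2H,2'H-[6,8'-bichromene]-2,2'-dione | COc1cc2oc(=O)c([Si](C)(C)C)c(OC)c2c(C)c1-c1c(OC)cc(C)c2c(OC)c([Si](C)(C)C)c(=O)oc12
A2 | alternative 1 | 3',5-diiodo-2,6'-dimethoxy-4',6-dimethyl-[1,1'-biphenyl]-2',4-diol | COc1cc(O)c(I)c(C)c1-c1c(OC)cc(C)c(I)c1O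
A3 | alternative 1 | 1-methoxy-2-(trimethylsilyl)acetylene | COC#C[Si](C)(C)C
A4 | alternative 2 | methyl 3-(2,6-dimethoxy-4-methylphenyl)-4,6-dimethoxy-2-methylbenzoate | COC(=O)c1c(C)c(-c2c(OC)cc(C)cc2OC)c(OC)cc1OC
A5 | alternative 2 | methyl 4-methoxy-6-methyl-2-oxo-2H-pyran-5-carboxylate | COC(=O)c1c(C)oc(=O)cc1OC
A6 | alternative 2 | 2-(methoxyethynyl)-1,3-dimethoxy-5-methylbenzene | COC#Cc1c(OC)cc(C)cc1OC
A7 | alternative 2 | carbon dioxide | O=C=O
A8 | alternative 3 | methyl 3-(2,4-dimethoxy-6-methylphenyl)-2,4-dihydroxy-6-methylbenzoate | COC(=O)c1c(C)cc(O)c(-c2c(OC)cc(OC)cc2C)c1O
A9 | alternative 3 | methyl 4-(2,4-dimethoxy-6-methylphenyl)-3-oxobutanoate | COC(=O)CC(=O)Cc1c(OC)cc(OC)cc1C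
A10 | alternative 3 | methyl but-2-ynoate | CC#CC(=O)OC
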